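**Retrosynthetic overview**
1. Last bond: the lactone C(=O)–O of the seven-membered dioxepinone ring, closed by intramolecular photochemical aroyl-radical addition to a quinone carbonyl oxygen (Klinger-type). Aldehyde + quinone is redox-isomeric with aryl ester + free ring A phenol, so this step also sets the final oxidation pattern.
2. Before that: the diaryl ether, by addition–elimination of the ring B phenol on a ring A chloroquinone.
3. Ring A from hydroquinone: oxidation to 2,5-dihydroxybenzoquinone, pyran annulation with 3-methylbut-2-enal, C-prenylation.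
4. Ring B from resorcinol: bis-silylation, meta C–H borylation/oxidation (third oxygen), ortho C-prenylation, ortho-formylation.
5. Ring order: pyran ring first (on the quinone), seven-membered lactone ring last; the silyl ethers are cleaved in the same pot.

Assumption: the target has no stereocentre and no stereogenic double bond (it is achiral), so no step has to set or protect configuration.

**Route**

Step 1
Reactants: 1 hydroquinone
Product: 2 2,5-dihydroxy-1,4-benzoquinone
Conditions: 50% aq. NaOH, 30% H2O2, 45–50 °C; then HCl
Reagents that add atoms: hydrogen peroxide, OO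
Why: Known alkaline peroxide oxidation of hydroquinone (in situ benzoquinone, two conjugate hydroxylation/re-oxidation cycles) that precipitates the product as its disodium salt.

Step 2
Reactants: 2 2,5-dihydroxy-1,4-benzoquinone; 3 3-methylbut-2-enal
Product: 4 6-hydroxy-2,2-dimethyl-2H-chromene-5,8-dione
Conditions: 2 (1.5 equiv), 3 (1.0 equiv, slow addition), ethylenediammonium diacetate (10 mol %), 1,4-dioxane, 80 °C
Reagents that add atoms: none
Why: Knoevenagel condensation at the nucleophilic ring CH of the vinylogous acid followed by oxa-6π electrocyclisation (formal [3+3], as in lawsone → dehydro-α-lapachone); excess 2 limits double annulation and the product settles as the para-quinone tautomer.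

Step 3
Reactants: 4 6-hydroxy-2,2-dimethyl-2H-chromene-5,8-dione; 5 1-bromo-3-methylbut-2-ene
Product: 6 6-hydroxy-2,2-dimethyl-7-(3-methylbut-2-en-1-yl)-2H-chromene-5,8-dione
Conditions: LiH, DMSO, 20 °C; then 5, 45 °C
Reagents that add atoms: none
Why: C-alkylation of the lithium salt of a 2-hydroxy-1,4-quinone at its only free ring carbon (the lawsone → lapachol reaction), the tight Li–O pairing favouring carbon over oxygen.

Step 4
Reactants: 7 resorcinol
Product: 8 1,3-bis(triisopropylsilyloxy)benzene
Conditions: iPr3SiCl (2.2 equiv), imidazole, DMF, 20 °C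
Reagents that add atoms: chlorotriisopropylsilane, CC(C)[Si](Cl)(C(C)C)C(C)C
Why: Standard phenol silylation; the bulky, base-stable silyl ethers later steer regiochemistry and come off with fluoride under near-neutral conditions.

Step 5
Reactants: 8 1,3-bis(triisopropylsilyloxy)benzene
Product: 10 3,5-bis(triisopropylsilyloxy)phenol, via arylboronate 9 (not isolated)
Conditions: B2pin2 (1.0 equiv), [Ir(OMe)(cod)]2 (1.5 mol %), 4,4'-di-tert-butyl-2,2'-bipyridine (3 mol %), THF, 80 °C; then Oxone (2KHSO5·KHSO4·K2SO4), acetone–H2O, 20 °C
Reagents that add atoms: bis(pinacolato)diboron, CC1(C)OB(OC1(C)C)B1OC(C)(C)C(C)(C)O1 (boron stays only in 9); potassium peroxymonosulfate, [K+].[O-]S(=O)(=O)OO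
Why: Sterically controlled Ir-catalysed C–H borylation (Hartwig–Miyaura type) goes to the only C–H not ortho to a silyloxy group, and one-pot ipso-oxidation of the C–B bond gives the phenol.

Step 6
Reactants: 10 3,5-bis(triisopropylsilyloxy)phenol; 5 1-bromo-3-methylbut-2-ene
Product: 11 2-(3-methylbut-2-en-1-yl)-3,5-bis(triisopropylsilyloxy)phenol
Conditions: NaH, toluene, 0 °C; then 5, 0 → 20 °C
Reagents that add atoms: none
Why: Ortho C-alkylation of a sodium phenoxide with an allylic bromide in a non-polar solvent; the two ortho carbons are equivalent and the para carbon is shielded between two triisopropylsilyloxy groups.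

Step 7
Reactants: 11 2-(3-methylbut-2-en-1-yl)-3,5-bis(triisopropylsilyloxy)phenol
Product: 12 2-hydroxy-3-(3-methylbut-2-en-1-yl)-4,6-bis(triisopropylsilyloxy)benzaldehyde
Conditions: MgCl2, Et3N, (CH2O)n, THF, 65 °C; then 1 M HCl
Reagents that add atoms: paraformaldehyde (formaldehyde), C=O
Why: Casnati–Skattebøl magnesium-phenoxide ortho-formylation is specific for the position ortho to the free OH, and only one such position is left.

Step 8
Reactants: 6 6-hydroxy-2,2-dimethyl-7-(3-methylbut-2-en-1-yl)-2H-chromene-5,8-dione; 12 2-hydroxy-3-(3-methylbut-2-en-1-yl)-4,6-bis(triisopropylsilyloxy)benzaldehyde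
Product: 14 2-{[2,2-dimethyl-7-(3-methylbut-2-en-1-yl)-5,8-dioxo-5,8-dihydro-2H-chromen-6-yl]oxy}-3-(3-methylbut-2-en-1-yl)-4,6-bis(triisopropylsilyloxy)benzaldehyde, via chloroquinone 13 (not isolated)
Conditions: (COCl)2, DMF (5 mol %), CH2Cl2, 0 °C, evaporate; then 12, Cs2CO3, MeCN, 0 → 20 °C
Reagents that add atoms: oxalyl chloride, ClC(=O)C(=O)Cl (chlorine stays only in 13)
Why: Vilsmeier-type conversion of the vinylogous acid into the vinylogous acid chloride, then addition–elimination of the phenoxide at the chlorine-bearing quinone carbon (chloride is the only good leaving group); anhydrous carbonate in MeCN leaves the aryl silyl ethers intact.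

Step 9
Reactants: 14 2-{[2,2-dimethyl-7-(3-methylbut-2-en-1-yl)-5,8-dioxo-5,8-dihydro-2H-chromen-6-yl]oxy}-3-(3-methylbut-2-en-1-yl)-4,6-bis(triisopropylsilyloxy)benzaldehyde
Product: 16 target depsidone CNP0263700.0, via bis-silyl depsidone 15 (not isolated)
Conditions: hν (450 nm LEDs), degassed PhCF3 (0.05 M), 20 °C; then Bu4NF, AcOH, THF, 0 °C
Reagents that add atoms: none
Why: Proposed new method: 450 nm light excites only the pyranoquinone, whose triplet abstracts the formyl hydrogen of a neighbouring molecule (the most hydridic C–H present); the nucleophilic aroyl radical then adds to the one quinone carbonyl oxygen it can reach, the one next to the diaryl ether, in a seven-membered closure that aromatises ring A, because all four quinone ring carbons are substituted and the usual C-acylation (which would lead to a xanthone) is blocked; the aryloxyl radical is reduced by hydrogen back-transfer from the semiquinone, which returns ground-state quinone, so the net change is a redox-neutral isomerisation of quinone + CHO into aryl ester + free phenol; the closest known reaction is the Klinger photoreaction of quinones with aldehydes (photo-Friedel–Crafts acylation), which gives hydroquinone monoesters with fully substituted quinones; buffered fluoride then cleaves both aryl silyl ethers without touching the lactone, the prenyl groups or the chromene, and no stereocentre is formed.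

**Compound list**

1 | hydroquinone (benzene-1,4-diol) | Oc1ccc(O)cc1 | starting material
2 | 2,5-dihydroxy-1,4-benzoquinone | O=C1C=C(O)C(=O)C=C1O | intermediate
3 | 3-methylbut-2-enal | CC(C)=CC=O | starting material
4 | 6-hydroxy-2,2-dimethyl-2H-chromene-5,8-dione | CC1(C)C=CC2=C(O1)C(=O)C=C(O)C2=O | intermediate
5 | 1-bromo-3-methylbut-2-ene (prenyl bromide) | CC(C)=CCBr | starting material
6 | 6-hydroxy-2,2-dimethyl-7-(3-methylbut-2-en-1-yl)-2H-chromene-5,8-dione | CC(C)=CCC1=C(O)C(=O)C2=C(OC(C)(C)C=C2)C1=O | intermediate
7 | resorcinol (benzene-1,3-diol) | Oc1cccc(O)c1 | starting material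
8 | 1,3-bis(triisopropylsilyloxy)benzene | CC(C)[Si](Oc1cccc(O[Si](C(C)C)(C(C)C)C(C)C)c1)(C(C)C)C(C)C | intermediate
9 | 2-[3,5-bis(triisopropylsilyloxy)phenyl]-4,4,5,5-tetramethyl-1,3,2-dioxaborolane | CC(C)[Si](Oc1cc(O[Si](C(C)C)(C(C)C)C(C)C)cc(c1)B1OC(C)(C)C(C)(C)O1)(C(C)C)C(C)C | intermediate
10 | 3,5-bis(triisopropylsilyloxy)phenol | CC(C)[Si](Oc1cc(O)cc(O[Si](C(C)C)(C(C)C)C(C)C)c1)(C(C)C)C(C)C | intermediate
11 | 2-(3-methylbut-2-en-1-yl)-3,5-bis(triisopropylsilyloxy)phenol | CC(C)=CCc1c(O)cc(O[Si](C(C)C)(C(C)C)C(C)C)cc1O[Si](C(C)C)(C(C)C)C(C)C | intermediate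
12 | 2-hydroxy-3-(3-methylbut-2-en-1-yl)-4,6-bis(triisopropylsilyloxy)benzaldehyde | CC(C)=CCc1c(O)c(C=O)c(O[Si](C(C)C)(C(C)C)C(C)C)cc1O[Si](C(C)C)(C(C)C)C(C)C | intermediate
13 | 6-chloro-2,2-dimethyl-7-(3-methylbut-2-en-1-yl)-2H-chromene-5,8-dione | CC(C)=CCC1=C(Cl)C(=O)C2=C(OC(C)(C)C=C2)C1=O | intermediate
14 | 2-{[2,2-dimethyl-7-(3-methylbut-2-en-1-yl)-5,8-dioxo-5,8-dihydro-2H-chromen-6-yl]oxy}-3-(3-methylbut-2-en-1-yl)-4,6-bis(triisopropylsilyloxy)benzaldehyde | CC(C)=CCC1=C(Oc2c(CC=C(C)C)c(O[Si](C(C)C)(C(C)C)C(C)C)cc(O[Si](C(C)C)(C(C)C)C(C)C)c2C=O)C(=O)C2=C(OC(C)(C)C=C2)C1=O | intermediate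
15 | bis(triisopropylsilyl) ether of the target (both ring B hydroxyls silylated; ring A phenol free) | CC(C)=CCc1c(O)c2c(c3c1Oc1c(CC=C(C)C)c(O[Si](C(C)C)(C(C)C)C(C)C)cc(O[Si](C(C)C)(C(C)C)C(C)C)c1C(=O)O3)C=CC(C)(C)O2 | intermediate
16 | target depsidone CNP0263700.0, a dibenzo[b,e][1,4]dioxepin-11-one. Ring B (acyl ring): OH ortho and OH para to the lactone carbonyl, prenyl on the carbon between the diaryl-ether oxygen and the para OH. Ring A, going round from the ester oxygen: carbon carrying the pyran CH=CH, carbon carrying the pyran oxygen (2,2-dimethyl-2H-pyran), free OH, prenyl, diaryl-ether oxygen. Achiral. | CC(C)=CCc1c(O)c2c(c3c1Oc1c(CC=C(C)C)c(O)cc(O)c1C(=O)O3)C=CC(C)(C)O2 | target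

**Totals**

Total step count: 9.
Longest linear sequence: 6 steps (steps 4–9, from resorcinol); the ring A branch is 3 steps (steps 1–3) and joins at step 8.

**Three steps most likely to fail**

Step 9 (photochemical ring closure). The excited quinone may instead react with its own neighbouring prenyl group (charge transfer and cyclisation to a chromenol, known for prenylquinones), or the donor-substituted quinone may abstract hydrogen too slowly. The fallback sets out from 14 and comes back to the route at 15. Compound 14 is treated with 1,4-dimethyl-1,2,4-triazolium iodide (10 mol %) and DBU (15 mol %) in THF at 20 °C under argon. The carbene adds to the aldehyde, and the resulting Breslow intermediate is a strong one-electron donor held next to the quinone acceptor. Electron transfer gives a ketyl-type radical and a semiquinone, which join at the adjacent semiquinone oxygen (or, after a second electron transfer, through the acyl azolium acylating that same oxygen). Loss of the carbene leaves the same lactone. No light is used, so the prenyl photochemistry is avoided. No new compound arises on this way (none, F0). The fluoride treatment of step 9 then gives 16.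

Step 8 (diaryl ether). The phenoxide of 12 is hindered on both sides and tied up by the formyl group, so displacement on the crowded chloroquinone may stall. The fallback sets out from 11 (with 13 generated from 6 as in step 8) and comes back to the route at 14. The unchelated, more nucleophilic phenol 11 is coupled with 13 (Cs2CO3, MeCN, 20 °C) to give 2,2-dimethyl-7-(3-methylbut-2-en-1-yl)-6-[2-(3-methylbut-2-en-1-yl)-3,5-bis(triisopropylsilyloxy)phenoxy]-2H-chromene-5,8-dione F1. Ring B is then formylated by Vilsmeier–Haack reaction (POCl3, DMF, 0 → 20 °C; aq. NaOAc). Attack is expected at the ring carbon between the aryloxy and one silyloxy group, because the only other free carbon lies between two triisopropylsilyloxy groups; this selectivity is the uncertain point of the fallback. The product is 14.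

Step 3 (C-prenylation of the hydroxyquinone). O-alkylation competes, as in the lapachol precedent. The fallback sets out from 4 and comes back to the route at 6. Compound 4 is alkylated without regard to site (K2CO3, acetone, 5, 20 °C), giving mainly the vinylogous ester 2,2-dimethyl-6-[(3-methylbut-2-en-1-yl)oxy]-2H-chromene-5,8-dione F2. The crude material is then treated with Pd(PPh3)4 (zerovalent palladium, 5 mol %) in THF at 50 °C. Ionisation gives a π-prenyl palladium cation and the hydroxyquinone anion, which recombine at carbon through the less substituted allyl terminus (Tsuji–Trost O-to-C allyl transfer) to give 6. Any 6 formed directly in the alkylation passes through unchanged.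

**Further compounds**

F0 | step 9 | none | none
F1 | step 8 | 2,2-dimethyl-7-(3-methylbut-2-en-1-yl)-6-[2-(3-methylbut-2-en-1-yl)-3,5-bis(triisopropylsilyloxy)phenoxy]-2H-chromene-5,8-dione | CC(C)=CCC1=C(Oc2cc(O[Si](C(C)C)(C(C)C)C(C)C)cc(O[Si](C(C)C)(C(C)C)C(C)C)c2CC=C(C)C)C(=O)C2=C(OC(C)(C)C=C2)C1=O
F2 | step 3 | 2,2-dimethyl-6-[(3-methylbut-2-en-1-yl)oxy]-2H-chromene-5,8-dione | CC(C)=CCOC1=CC(=O)C2=C(C=CC(C)(C)O2)C1=O
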